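One minute of gamma holds 2.30 min of zeta, if what counts is enzyme working for a time.

| flask | starting material | second substrate | free enzyme | remark | time |
|---|---|---|---|---|---|
| zeta | 13 mM | 14.3 mM (in portions, 3) | 8.7 µM | run made earlier; portions every 40 s |  |
| gamma | 13 mM | 14.3 mM (in portions, 3) | 20 µM | run made earlier; portions every 40 s |  |
| flask | 13 mM | 14.3 mM (in portions, 3) | 13 µM | the portions of second substrate follow each other after 40 s, the first at the start | 6.0 min |

| run | time / min | starting material / % | target / % |
|---|---|---|---|
| zeta | 0.200 | 97.7 | 2.4 |
| zeta | 0.500 | 95.6 | 5.4 |
| zeta | 1.00 | 88.1 | 12.2 |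
| zeta | 1.50 | 79.7 | 21.9 |
| zeta | 2.00 | 70.6 | 27.5 |
| zeta | 3.00 | 55.5 | 44.1 |
| zeta | 4.00 | 45.2 | 58.2 |
| gamma | 0.250 | 92.3 | 7.0 |
| gamma | 0.417 | 90.2 | 8.7 |
| gamma | 0.667 | 85.5 | 13.1 |
| gamma | 1.00 | 74.6 | 25.6 |
| gamma | 1.50 | 62.5 | 38.7 |
| gamma | 2.50 | 32.5 | 67.3 |
| gamma | 4.00 | 11.3 | 89.2 |

(standard deviation of a reading: 1 percentage point)

1. why nothing more happens at 6.0 min, or that something still does (forward and back rates have come level / all of the starting material has reacted / the second substrate has run out first / no working catalyst is left / it is still moving)
2. conversion of starting material at 6.0 min
3. amount of target at 6.0 min, in percent of the starting material charged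
4. amount of target if the flask were left three thousand times as long, in percent of the starting material charged

- the reaction counts as stopped when no species that holds the starting material changes by six tenths of a point or more over the second half of the time

In these runs c(starting material) is 1000 times c(free enzyme), and gamma's last reading of starting material plus target sums to 101%, so the catalyst holds no visible material and target can be read as conversion. Suppose that whatever the enzyme binds settles fast against these minutes (the quasi-steady state). With equal charges, the rate is then proportional to c(free enzyme) at a given composition, and composition follows c(free enzyme) times time. For the flask at 6.0 min, that product divided by gamma's c(free enzyme) reads 3.90 min. This is the gamma clock: the time at which gamma has had the same enzyme-time.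

| run | free enzyme | own clock | gamma clock | starting material |
|---|---|---|---|---|
| zeta | 8.7 µM | 2.00 min | 0.870 min | 70.6% |
| gamma | 20 µM | 1.00 min | 1.00 min | 74.6% |
| zeta | 8.7 µM | 4.00 min | 1.74 min | 45.2% |
| gamma | 20 µM | 1.50 min | 1.50 min | 62.5% |
| gamma | 20 µM | 2.50 min | 2.50 min | 32.5% |
| gamma | 20 µM | 4.00 min | 4.00 min | 11.3% |
| flask | 13 µM | 6.0 min | 3.90 min | asked |

Read the first two rows together: zeta, earlier on this clock, has less left than gamma. The third row shows the same lead once the clocks are matched: a straight line between gamma's next two rows gives 55.3% at zeta's 1.74 min, and zeta's reading of 45.2% lies below that. The portions come by the wall clock, so zeta's last lands at 0.580 min on the gamma clock and gamma's at 1.33 min, which is earlier for zeta. The flask's last row sits just before gamma's. Stepping back along gamma's last stretch gives 12.7% left, or perhaps a little less, so I reckon 87.3% conversion and as much target. That stretch lost 21 percentage points, so the flask should still be moving.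

The forecast says it is still moving, with conversion 85% (76% to 92%), target 85% (75% to 92%) and 99% (88% to 100%) after the long wait, noting “Neither run shows clear catalyst death or an equilibrium plateau”; its conversion stands lower than mine.

The flask gives it is still moving, conversion 89.4%, target 89.4%, and 100% after the long wait.

    starting material + free enzyme ⇌ first complex (K = 190 L mol⁻¹, k = 44000 L mol⁻¹ s⁻¹)
    first complex ⇌ loaded enzyme + first product (K = 0.0510 M, k = 31.0 s⁻¹)
    second substrate + loaded enzyme ⇌ second complex (K = 53.0 L mol⁻¹, k = 3.00 × 10⁵ L mol⁻¹ s⁻¹)
    second complex → free enzyme + target (k = 16.0 s⁻¹)

At 3.90 min on the gamma clock, the flask has 2.1 points less starting material left than I reckoned, on the side the portions pointed to. A flask with 0.0032 mM of free enzyme reads 0.960 min on the gamma clock at 6.0 min, and it holds 63% of its starting material, less than gamma's 74.6% at 1.00 min. The main reason the flask is unfinished at 6.0 min is first complex falling back to starting material and free enzyme: the run without that step converts 97.5%, against 89.4%.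

Readings and results come from a simulation with constants of no real substance, and the scatter is random.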